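In a one-step world, other conformer simply turns into isomer of the product. The north run gives that step a rate constant k, read as isomer gained per hour per amount of conformer present between 0.500 h and 1.50 h: k = 0.388 h⁻¹. In such a world, by 6.00 h each point of the charge moved from substrate to conformer would add 0.902 of a point of isomer.

all flasks: substrate 0.10 M
- south-east: other conformer 0.045 M; run made earlier
- east: other conformer 0.084 M; run made earlier
- north: other conformer 0.11 M; run made earlier
- Tuesday's: other conformer 0.0500 M; time 6.0 h
- Wednesday's: other conformer 0.120 M; time 6.0 h

| run | time / h | isomer of the product / % | other conformer / % | substrate / % | target / % |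
|---|---|---|---|---|---|
| south-east | 0.500 | 5.3 | 28.4 | 65.0 | 2.5 |
| south-east | 0.833 | 9.2 | 26.2 | 61.5 | 3.0 |
| south-east | 1.50 | 15.5 | 23.1 | 55.8 | 6.5 |
| south-east | 3.00 | 26.4 | 17.7 | 43.5 | 11.7 |
| south-east | 6.00 | 40.5 | 10.4 | 27.0 | 20.3 |
| east | 1.33 | 17.9 | 30.1 | 46.4 | 4.5 |
| east | 2.50 | 28.6 | 21.8 | 39.3 | 11.1 |
| east | 4.00 | 37.6 | 15.1 | 31.7 | 14.8 |
| east | 5.00 | 41.9 | 11.5 | 26.2 | 18.0 |
| east | 6.00 | 44.8 | 9.5 | 22.7 | 21.9 |
| north | 0.500 | 9.7 | 43.6 | 45.9 | 1.4 |
| north | 1.50 | 24.1 | 30.7 | 40.7 | 5.3 |
| north | 3.00 | 35.3 | 19.4 | 33.0 | 11.5 |
| north | 4.00 | 40.7 | 15.3 | 29.4 | 14.5 |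
| north | 6.00 | 47.3 | 10.5 | 21.4 | 21.3 |

(standard deviation of a reading: 0.5 percentage points)



- which of these there is most of at the end, counted by the substrate in it, Tuesday's (isomer of the product / substrate / other conformer / target)
- which of these there is most of at the end, counted by the substrate in it, Wednesday's (isomer of the product / substrate / other conformer / target)
- final amount of the leader among these, as a percentage of the substrate and other conformer together charged, in Tuesday's
- final amount of the leader among these, as a percentage of the substrate and other conformer together charged, in Wednesday's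

The runs showed something weaker. I took s, the conformer's share of the charge, which was 31.0% in the south-east run and 52.4% in the north run, while the isomer at 6.00 h read 40.5% and 47.3%. I called the isomer gained per point of s at that time the charge memory m, the sensitivity of this yield to the charge, and it came to 0.319, about a third of the one-step figure. The south-east run pointed to a second road to isomer: from 1.50 h to 6.00 h its substrate fell by 29 percentage points while target rose by 14 points, about half, so I supposed that at least part of the rest had gone on into conformer.

I tested m on the east run, which I had kept out of the slope: at s = 45.7% it gave 45.2% against a reading of 44.8%. Tuesday's, at s = 33.3%, lay just beyond the south-east run, so I reckoned 41.2%. Wednesday's, at s = 54.5%, lay just beyond the north run, so I reckoned 48.0%. Isomer stood ahead of substrate by 14 points in the south-east run and by 26 points in the north run, so I named isomer as the leader in both new flasks.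

The forecast, “interpolating toward east gives isomer”, named isomer of the product at 41.2% for Tuesday's and isomer of the product at 48% for Wednesday's.

Tuesday's ended with isomer of the product ahead at 41.5%, and Wednesday's with isomer of the product ahead at 47.8%, against my 41.2% and 48.0%.

substrate ⇌ other conformer (K = 1.30, k = 3.70 × 10⁻⁵ s⁻¹); substrate → target (k = 1.80 × 10⁻⁵ s⁻¹); other conformer → isomer of the product (k = 1.10 × 10⁻⁴ s⁻¹); target ⇌ isomer of the product (K = 1.50, k = 3.80 × 10⁻⁵ s⁻¹) With the back reaction of conformer to substrate struck out, Tuesday's reached 46.0% of isomer. A further flask like Wednesday's but charged with 0.048 M of conformer has s = 32.4%, and m carried on from the south-east run puts its isomer at 40.9%; that flask stood at 41.2%.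

(All runs are simulated for substances that don't exist, noise included.)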